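The route rests on cutting two neighbouring bonds of ring A, C8a–O1 and C4a–C4. This leaves 3,4,5,6-tetramethoxybenzyne and a (Z)-α-methoxycinnamic acid that carries O1, C4, C3-OMe, C2 and ring B. The feature exploited is that C5, C6, C7 and C8 of ring A all bear oxygen. With four OMe groups the aryne across C4a–C8a is symmetric, so only one adduct can arise. In one operation the carboxylate oxygen adds and the acyl group shifts to the adjacent carbon, giving the hexasubstituted 2'-hydroxychalcone. The precursors are a silylaryl triflate and a dry cesium carboxylate. Oxidative O1–C2 closure, then chelation-guided release of C5-OH (peri to C4=O) with debenzylation, finishes the route.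

Key step: step 7

Remark: the target has no stereocentre. The chiral species that arise in passing (a four-membered alkoxide, a flavanone) are racemic, are drawn as one enantiomer, and lose their stereocentres before the target is reached.

Step 1
Reactants: 1 2,3,4-trimethoxybenzaldehyde
Product: 3 2,3,4-trimethoxyphenol, via 2,3,4-trimethoxyphenyl formate 2 (not isolated)
Conditions: 30% aq H2O2 (1.3 equiv), H2SO4 (cat.), MeOH, rt
Reagents that add atoms: hydrogen peroxide, OO
Why: Acid-catalysed Dakin-type (Baeyer–Villiger) oxidation, in which the electron-rich aryl group migrates from the aldehyde perhydrate to oxygen to give formate 2, methanol cleaves the formate in the same pot, and the three methyl ethers are inert to dilute acidic peroxide.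

Step 2
Reactants: 3 2,3,4-trimethoxyphenol
Product: 4 1,2,3,4-tetramethoxybenzene
Conditions: MeI (1.5 equiv), K2CO3 (2 equiv), acetone, reflux
Reagents that add atoms: iodomethane, CI
Why: Williamson ether synthesis at the only acidic site, giving a symmetric arene whose two ring CH positions are equivalent.

Step 3
Reactants: 4 1,2,3,4-tetramethoxybenzene
Product: 7 2,3,4,5-tetramethoxyphenol, via aryllithium 5 (not isolated), via dimethyl arylboronate 6 (not isolated)
Conditions: n-BuLi (1.2 equiv), TMEDA (1.2 equiv), THF, 0 °C; B(OMe)3 (1.5 equiv), −78 °C → rt; AcOH, 30% aq H2O2, 0 °C → rt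
Reagents that add atoms: hydrogen peroxide, OO
Why: Directed ortho-metalation beside a terminal OMe (the two free CH positions are equivalent, so only 5 can form), borate trapping to 6 and peroxide-induced 1,2-aryl shift from boron to oxygen should give the phenol, while the mildly acidic oxidation medium shields this air-sensitive phenol from base-promoted quinone formation.

Step 4
Reactants: 7 2,3,4,5-tetramethoxyphenol
Product: 8 2-bromo-3,4,5,6-tetramethoxyphenol
Conditions: NBS (1.0 equiv), CH2Cl2, −78 → 0 °C, dark
Reagents that add atoms: N-bromosuccinimide, O=C1CCC(=O)N1Br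
Why: Electrophilic aromatic bromination at the single remaining ring CH (ortho to OH), so no regiochemical choice exists, and one equivalent of NBS under cold anhydrous conditions disfavours oxidative demethylation to a quinone.

Step 5
Reactants: 8 2-bromo-3,4,5,6-tetramethoxyphenol
Product: 11 2,3,4,5-tetramethoxy-6-(trimethylsilyl)phenyl trifluoromethanesulfonate, via aryl trimethylsilyl ether 9 (not isolated), via lithium silylphenoxide 10 (not isolated)
Conditions: HMDS (1.0 equiv), THF, reflux, then evaporate; n-BuLi (1.1 equiv), THF, −100 → −78 °C; Tf2O (1.2 equiv), −100 → −78 °C; aq NaHCO3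
Reagents that add atoms: hexamethyldisilazane, C[Si](C)(C)N[Si](C)(C)C; trifluoromethanesulfonic anhydride, O=S(=O)(OS(=O)(=O)C(F)(F)F)C(F)(F)F
Why: O-Silylation, then bromine–lithium exchange followed at once by a 1,3 O-to-C silyl shift (retro-Brook rearrangement) to phenoxide 10, and O-sulfonylation with Tf2O form the standard sequence to silylaryl triflates, to which the methyl ethers are inert.

Step 6
Reactants: 12 2,4-bis(benzyloxy)benzaldehyde; 13 methyl methoxyacetate
Product: 15 (Z)-3-[2,4-bis(benzyloxy)phenyl]-2-methoxyacrylic acid (OMe and aryl on the same side of the alkene), via methyl ester 14 (not isolated)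
Conditions: 13 (3 equiv), NaOMe (3 equiv), MeOH, reflux; 2 M aq NaOH, reflux; cold 1 M HCl to pH 2–3
Reagents that add atoms: sodium hydroxide, [Na+].[OH-]
Why: Claisen-type aldol condensation of the ester enolate with the non-enolisable aldehyde and E1cB loss of hydroxide should give the thermodynamically preferred Z enoate 14 (aryl trans to the ester), which hydroxide saponifies in the same pot while the benzyl and enol ethers tolerate base.

Step 7
Reactants: 11 2,3,4,5-tetramethoxy-6-(trimethylsilyl)phenyl trifluoromethanesulfonate; 15 (Z)-3-[2,4-bis(benzyloxy)phenyl]-2-methoxyacrylic acid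
Product: 20 (Z)-3-[2,4-bis(benzyloxy)phenyl]-1-(2-hydroxy-3,4,5,6-tetramethoxyphenyl)-2-methoxyprop-2-en-1-one, via cesium carboxylate 16 (not isolated), via 3,4,5,6-tetramethoxybenzyne 17 (not isolated), via aryl-anion ester 18 (not isolated), via benzoxete alkoxide 19 (not isolated)
Conditions: 15 (1.5 equiv), Cs2CO3 (0.75 equiv), MeOH, rt, evaporate, PhMe azeotrope, vacuum; 11 (1.0 equiv), CsF (3 equiv, dried), THF (0.02 M), sealed tube, 120 °C; cold 0.5 M HCl
Reagents that add atoms: none
Why: Fluoride attacks silicon in 11 and triflate departs, so the sparingly soluble CsF releases the symmetric aryne 17 slowly; carboxylate 16 adds through oxygen (C8a–O1), the resulting aryl anion 18 attacks its own ester carbonyl to give the strained alkoxide 19, and C–O scission of 19 leaves the aryl ketone (C4a–C4) and the phenoxide of 20. The closest known reaction type is exactly this fluoride-induced insertion of silylaryl-triflate arynes into the C–O bond of carboxylic acids (O-arylation followed by an anionic ortho-Fries-type 1,3-acyl shift), which is established for α,β-unsaturated acids and for alkoxy-substituted arynes. No permanent ring is closed: the only ring formed is the four-membered one of 19, made by 4-exo-trig attack and opened again at once. No stereocentre reaches the product, the centre in 19 being racemic and transient, and the Z alkene is simply carried through. Regioselectivity is not needed because both aryne carbons of 17 are equivalent and each is flanked by an inductively activating OMe; the chemoselectivity that is needed, acyl capture by 18 instead of protonation to the plain aryl ester or attack at the β-carbon, should follow from the proton-free medium, high dilution and heat, and from a β-carbon that is hindered and made electron-rich by the α-OMe and the dialkoxyaryl group. An excess of 16 keeps the hindered product phenoxide from competing for 17, and any flavanone 21 that forms by spontaneous oxa-Michael closure is taken on together with 20.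

Step 8
Reactants: 20 (Z)-3-[2,4-bis(benzyloxy)phenyl]-1-(2-hydroxy-3,4,5,6-tetramethoxyphenyl)-2-methoxyprop-2-en-1-one
Product: 22 2-[2,4-bis(benzyloxy)phenyl]-3,5,6,7,8-pentamethoxy-4H-chromen-4-one, via 3-methoxyflavanone 21 (not isolated)
Conditions: I2 (10 mol %), DMSO, 120 °C; aq Na2S2O3
Reagents that add atoms: none
Why: Iodine/DMSO oxidative cyclisation of a 2'-hydroxychalcone, in which 6-endo-trig oxa-Michael addition of the phenol to C2 gives flavanone 21, iodination of its enol at C3 and loss of HI across C2–C3 aromatise ring C, DMSO reoxidises HI to I2, and both transient stereocentres vanish.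

Step 9
Reactants: 22 2-[2,4-bis(benzyloxy)phenyl]-3,5,6,7,8-pentamethoxy-4H-chromen-4-one
Product: 23 5,2',4'-trihydroxy-3,6,7,8-tetramethoxyflavone
Conditions: BCl3 (6 equiv, 1 M in CH2Cl2), C6HMe5 (6 equiv), CH2Cl2, −78 → 0 °C; H2O, then 1 M HCl, rt
Reagents that add atoms: none
Why: Lewis-acid ether cleavage under chelation control, in which BCl3 ionises both aryl benzyl ethers at −78 °C while pentamethylbenzene traps the benzyl cation by Friedel–Crafts alkylation so that the resorcinol ring B is not C-benzylated, and on warming boron bound to C4=O forms a six-membered chelate with O5 from which chloride removes the methyl group, whereas C3-OMe would need a strained five-membered chelate and the C6, C7 and C8 ethers have no carbonyl anchor.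

Compound list
1 | 2,3,4-trimethoxybenzaldehyde | COc1ccc(C=O)c(OC)c1OC | starting material
2 | 2,3,4-trimethoxyphenyl formate | COc1ccc(OC=O)c(OC)c1OC | intermediate (not isolated)
3 | 2,3,4-trimethoxyphenol | COc1ccc(O)c(OC)c1OC | intermediate
4 | 1,2,3,4-tetramethoxybenzene | COc1ccc(OC)c(OC)c1OC | intermediate
5 | (2,3,4,5-tetramethoxyphenyl)lithium | [Li]c1cc(OC)c(OC)c(OC)c1OC | intermediate (not isolated)
6 | dimethyl (2,3,4,5-tetramethoxyphenyl)boronate | COB(OC)c1cc(OC)c(OC)c(OC)c1OC | intermediate (not isolated)
7 | 2,3,4,5-tetramethoxyphenol | COc1cc(O)c(OC)c(OC)c1OC | intermediate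
8 | 2-bromo-3,4,5,6-tetramethoxyphenol | COc1c(O)c(Br)c(OC)c(OC)c1OC | intermediate
9 | (2-bromo-3,4,5,6-tetramethoxyphenoxy)trimethylsilane | COc1c(O[Si](C)(C)C)c(Br)c(OC)c(OC)c1OC | intermediate (not isolated)
10 | lithium 2,3,4,5-tetramethoxy-6-(trimethylsilyl)phenoxide | COc1c([O-])c([Si](C)(C)C)c(OC)c(OC)c1OC.[Li+] | intermediate (not isolated)
11 | 2,3,4,5-tetramethoxy-6-(trimethylsilyl)phenyl trifluoromethanesulfonate | COc1c(OC)c(OC)c(OS(=O)(=O)C(F)(F)F)c([Si](C)(C)C)c1OC | intermediate
12 | 2,4-bis(benzyloxy)benzaldehyde | O=Cc1ccc(OCc2ccccc2)cc1OCc1ccccc1 | starting material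
13 | methyl methoxyacetate | COCC(=O)OC | starting material
14 | methyl (Z)-3-[2,4-bis(benzyloxy)phenyl]-2-methoxyacrylate | CO/C(=C\c1ccc(OCc2ccccc2)cc1OCc1ccccc1)C(=O)OC | intermediate (not isolated)
15 | (Z)-3-[2,4-bis(benzyloxy)phenyl]-2-methoxyacrylic acid | CO/C(=C\c1ccc(OCc2ccccc2)cc1OCc1ccccc1)C(=O)O | intermediate
16 | cesium (Z)-3-[2,4-bis(benzyloxy)phenyl]-2-methoxyacrylate | CO/C(=C\c1ccc(OCc2ccccc2)cc1OCc1ccccc1)C(=O)[O-].[Cs+] | intermediate (not isolated)
17 | 3,4,5,6-tetramethoxybenzyne | COC1=C(OC)C(OC)=C(OC)C#C1 | intermediate (not isolated)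
18 | cesium salt of the C6 carbanion of 2,3,4,5-tetramethoxyphenyl (Z)-3-[2,4-bis(benzyloxy)phenyl]-2-methoxyacrylate | CO/C(=C\c1ccc(OCc2ccccc2)cc1OCc1ccccc1)C(=O)Oc1[c-]c(OC)c(OC)c(OC)c1OC.[Cs+] | intermediate (not isolated)
19 | cesium 2-{(Z)-2-[2,4-bis(benzyloxy)phenyl]-1-methoxyvinyl}-3,4,5,6-tetramethoxy-2H-benzo[b]oxet-2-olate, racemic, one enantiomer drawn | CO/C(=C\c1ccc(OCc2ccccc2)cc1OCc1ccccc1)[C@@]1([O-])Oc2c(OC)c(OC)c(OC)c(OC)c21.[Cs+] | intermediate (not isolated)
20 | (Z)-3-[2,4-bis(benzyloxy)phenyl]-1-(2-hydroxy-3,4,5,6-tetramethoxyphenyl)-2-methoxyprop-2-en-1-one | COc1c(OC)c(OC)c(C(=O)/C(OC)=C/c2ccc(OCc3ccccc3)cc2OCc2ccccc2)c(O)c1OC | intermediate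
21 | rac-trans-2-[2,4-bis(benzyloxy)phenyl]-3,5,6,7,8-pentamethoxychroman-4-one, drawn as (2R,3R) | C(c1ccccc1)Oc1ccc(c(OCc2ccccc2)c1)[C@@H]1[C@H](C(=O)c2c(OC)c(OC)c(OC)c(OC)c2O1)OC | intermediate (not isolated)
22 | 2-[2,4-bis(benzyloxy)phenyl]-3,5,6,7,8-pentamethoxy-4H-chromen-4-one | COc1c(OC)c(OC)c2c(=O)c(OC)c(-c3ccc(OCc4ccccc4)cc3OCc3ccccc3)oc2c1OC | intermediate
23 | 5,2',4'-trihydroxy-3,6,7,8-tetramethoxyflavone | COc1c(OC)c(O)c2c(=O)c(OC)c(-c3ccc(O)cc3O)oc2c1OC | target

Total step count: 9. Longest linear sequence: 8 (steps 1, 2, 3, 4, 5, 7, 8, 9).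

Steps most likely to fail

Step 7, aryne insertion.
- **What may go wrong:** The aryl anion may be protonated before the acyl group moves, so the reaction stops at plain O-arylation. The aryne may undergo cycloaddition with the electron-rich styrene or enol ether unit. The product phenoxide may be arylated a second time. Aryne release from the crowded silane may be sluggish.
- **Fallback:** It avoids the aryne and sets out from bromophenol 8 and acid 15. Esterification (EDC·HCl, DMAP, CH2Cl2) should give 2-bromo-3,4,5,6-tetramethoxyphenyl (Z)-3-[2,4-bis(benzyloxy)phenyl]-2-methoxyacrylate F1. Bromine–lithium exchange (n-BuLi, THF/Et2O, −100 °C), which is faster than carbonyl addition, produces the lithium counterpart of the same aryl anion. That anion undergoes the known halogen–metal-exchange-induced anionic Fries 1,3-acyl shift, and after NH4Cl quench the route is rejoined at 20.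

Step 8, oxidative ring closure.
- **What may go wrong:** HI may build up at high temperature, causing loss of benzyl groups or hydrolysis of the enol ether. The activated ring B may be iodinated. The reaction may stall at the flavanone stage.
- **Fallback:** It separates closure from oxidation and runs without acid, starting from 20 or its mixture with 21. NaOAc in refluxing EtOH completes the oxa-Michael closure to isolated flavanone 21. Soft enolisation (TMSOTf, Et3N, CH2Cl2, 0 °C) gives the silyl enol ether rac-2-[2,4-bis(benzyloxy)phenyl]-3,5,6,7,8-pentamethoxy-4-(trimethylsilyloxy)-2H-chromene F2. DDQ with 2,6-lutidine in CH2Cl2 at rt abstracts hydride from C2 of this 2H-chromene. The 4-silyloxyflavylium ion then loses its silyl group, and the route is rejoined at 22.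

Step 9, one-pot triple deprotection.
- **What may go wrong:** Neighbouring ethers may be over-cleaved (C6-OMe once boron sits on O5, or C3-OMe). C5 demethylation may be incomplete at the temperature that spares the others. Ring B may be C-benzylated if cation trapping is too slow.
- **Fallback:** It uses two orthogonal operations and sets out from 22. Hydrogenolysis (H2, 10% Pd/C, EtOAc/MeOH, rt) removes only the benzyl groups to give 2-(2,4-dihydroxyphenyl)-3,5,6,7,8-pentamethoxychromen-4-one F3. The milder AlCl3 in MeCN (gentle heat, then dilute HCl to break the aluminium chelate) cleaves the carbonyl-chelated C5-OMe alone, and the route is rejoined at 23.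

Further compounds
F1 | step 7 | 2-bromo-3,4,5,6-tetramethoxyphenyl (Z)-3-[2,4-bis(benzyloxy)phenyl]-2-methoxyacrylate | CO/C(=C\c1ccc(OCc2ccccc2)cc1OCc1ccccc1)C(=O)Oc1c(Br)c(OC)c(OC)c(OC)c1OC
F2 | step 8 | rac-2-[2,4-bis(benzyloxy)phenyl]-3,5,6,7,8-pentamethoxy-4-(trimethylsilyloxy)-2H-chromene, one enantiomer drawn | COC1=C(O[Si](C)(C)C)c2c(OC)c(OC)c(OC)c(OC)c2O[C@@H]1c1ccc(OCc2ccccc2)cc1OCc1ccccc1
F3 | step 9 | 2-(2,4-dihydroxyphenyl)-3,5,6,7,8-pentamethoxychromen-4-one | COc1c(OC)c(OC)c2c(=O)c(OC)c(-c3ccc(O)cc3O)oc2c1OC
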